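**Retrosynthetic overview**
- The target is read as two diastereomeric 3-methylquinolizidin-2-one units tied head-to-tail by two (CH2)5 chains (C9 of one unit to C1 of the other): unit A is 1S,3S,9R,9aR (H9/H9a trans) and unit B is 1R,3S,9S,9aR (H9/H9a cis). C1 and C3 are ketone α-centres and are left to thermodynamics, so only C9 and C9a need control.
- Both piperidine rings (ring A of each unit) are masked as pyridines. The key step is an Ir-catalysed asymmetric hydrogenation of a ring-fused pyridinium salt, run twice with opposite ligand hands.
- Unit A: ring B is closed on a pyridine by aza-Michael addition, the pyridinium is hydrogenated (cis), C9a is equilibrated to trans while C1 is still unsubstituted, and C1 is then alkylated axially with the second pyridine.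
- Unit B: the second pyridine is acylated, the 16-membered carbocycle is closed by C-alkylation of the pyridylmethyl ketone enolate, ring B is closed on nitrogen, and the final cis-hydrogenation is left kinetic.
- Ring order: ring B of unit A, ring A of unit A (saturation), 16-membered carbocycle, ring B of unit B, ring A of unit B (saturation).

Convention: quinolizidine numbering (C1–C4, N5, C6–C9, C9a); ring A is N5/C6–C9/C9a, ring B holds the ketone.

Ligand choice: the enantiomer that gives 9R in step 3 is to be identified in a first trial on compound 7.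

Note: the CIP label at C9a changes from S (compound 9) to R (compound 11 onward) only because C1 gains priority over C9. No bond at C9a is touched.

**Step 1**
Reactants: 1 3-bromo-2-methylpyridine; 2 5-chloropent-1-ene
Product: 4 3-(5-chloropentyl)-2-methylpyridine, via B-alkyl borane 3 (not isolated)
Conditions: 2, 9-borabicyclo[3.3.1]nonane (9-BBN-H), THF, 0 to 25 °C; then 1, Pd(dppf)Cl2 (3 mol %), K3PO4, THF/H2O, 65 °C
Reagents that add atoms: none
Why: anti-Markovnikov hydroboration followed by B-alkyl Suzuki–Miyaura coupling joins the primary carbon to C3 of the bromopyridine, and the primary alkyl chloride is inert to the palladium catalyst.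

**Step 2**
Reactants: 4 3-(5-chloropentyl)-2-methylpyridine; 5 methyl 3-methoxy-2-methylpropanoate (racemic)
Product: 7 9-(5-chloropentyl)-3-methyl-2-oxo-1,2,3,4-tetrahydroquinolizin-5-ium chloride (C3 racemic), via methoxy ketone 6 (not isolated)
Conditions: LiN(iPr)2 (2.1 equiv), THF, −78 °C; 5 (1.3 equiv); then conc. HCl, AcOH, 80 °C
Reagents that add atoms: hydrogen chloride, Cl
Why: lateral lithiation of the 2-methyl group and Claisen-type acylation give the 2-pyridylmethyl ketone, after which acid eliminates methanol and the pyridine nitrogen closes ring B by 6-endo aza-Michael addition; C3 is a labile α-centre and is set later.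

**Step 3**
Reactants: 7 9-(5-chloropentyl)-3-methyl-2-oxo-1,2,3,4-tetrahydroquinolizin-5-ium chloride
Product: 9 (3S,9R,9aS)-9-(5-chloropentyl)-3-methyloctahydro-2H-quinolizin-2-one (trans-fused; H9/H9a trans; methyl equatorial), via cis quinolizidinone 8 (not isolated)
Conditions: H2 (50 bar), [Ir(cod)Cl]2 (1 mol %), SegPhos (2.2 mol %, the enantiomer that gives 9R), CH2Cl2/MeOH, 40 °C; then NaOMe (1.3 equiv), MeOH, 60 °C
Reagents that add atoms: none
Why: Proposed new method: the iridium hydride reduces the pyridinium stepwise (hydride addition, enamine protonation, iminium reduction) and the chiral bisphosphine fixes the face of the last hydride transfer at C9a while C9 equilibrates through the enamine, giving the cis 9R,9aR amine as in the known Ir-catalysed asymmetric hydrogenation of 2-alkyl and 2,3-disubstituted N-alkylpyridinium salts (the ring-fused 2-acylmethyl salt is an untested member of that class); methoxide then epimerises C9a by retro-aza-Michael/aza-Michael addition to the all-equatorial trans-fused ketone (no C1 substituent, so no peri strain) and sets C3 by enolisation.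

**Step 4**
Reactants: 4 3-(5-chloropentyl)-2-methylpyridine
Product: 10 3-(5-iodopentyl)-2-methylpyridine
Conditions: NaI (5 equiv), acetone, 0.05 M, 50 °C, dark; used at once
Reagents that add atoms: sodium iodide, [Na+].[I-]
Why: Finkelstein exchange driven by precipitation of NaCl; dilution and immediate use limit self-quaternisation of the hindered pyridine nitrogen.

**Step 5**
Reactants: 9 (3S,9R,9aS)-9-(5-chloropentyl)-3-methyloctahydro-2H-quinolizin-2-one; 10 3-(5-iodopentyl)-2-methylpyridine
Product: 11 (1S,3S,9R,9aR)-9-(5-chloropentyl)-3-methyl-1-[5-(2-methylpyridin-3-yl)pentyl]octahydro-2H-quinolizin-2-one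
Conditions: 9, LiN(iPr)2 (1.05 equiv), THF, −78 °C; then 10 (1.2 equiv), DMPU, −78 to −20 °C
Reagents that add atoms: none
Why: kinetic deprotonation at the less substituted C1 and SN2 alkylation of the lithium enolate by the primary iodide; the electrophile enters axially (anti to the axial C9a–H, the equatorial path being blocked by the C9 chain), giving 1S, which is also the thermodynamic epimer because an equatorial C1 chain would be syn-pentane with the C9 chain.

**Step 6**
Reactants: 11 (1S,3S,9R,9aR)-9-(5-chloropentyl)-3-methyl-1-[5-(2-methylpyridin-3-yl)pentyl]octahydro-2H-quinolizin-2-one; 5 methyl 3-methoxy-2-methylpropanoate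
Product: 12 (1S,3S,9R,9aR)-9-(5-chloropentyl)-1-{5-[2-(4-methoxy-3-methyl-2-oxobutyl)pyridin-3-yl]pentyl}-3-methyloctahydro-2H-quinolizin-2-one (side-chain methyl centre epimeric)
Conditions: LiN(iPr)2 (3.1 equiv), THF, −78 °C; 5 (1.5 equiv); AcOH quench
Reagents that add atoms: none
Why: the first equivalent of base turns the ring ketone into its enolate (protection in the flask), the second lithiates the 2-methyl group of the pyridine, and Claisen-type acylation by the ester gives the pyridylmethyl ketone, which is held as its enolate until the quench; any scrambling at C1 or C3 of unit A is corrected by later enolisation.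

**Step 7**
Reactants: 12 (1S,3S,9R,9aR)-9-(5-chloropentyl)-1-{5-[2-(4-methoxy-3-methyl-2-oxobutyl)pyridin-3-yl]pentyl}-3-methyloctahydro-2H-quinolizin-2-one
Product: 15 macrocyclic pyridinium chloride hydrochloride (unit A complete; ring B of unit B closed on the pyridine nitrogen; C1 and C3 of unit B labile), via iodide 13 (not isolated), via open-tail macrocycle 14 (not isolated)
Conditions: NaH (1.05 equiv), THF, 0 °C; syringe pump into NaI, MeCN, 70 °C (1 mM); then conc. HCl, AcOH, 60 °C
Reagents that add atoms: hydrogen chloride, Cl
Why: one equivalent of NaH removes only the doubly activated C1–H of the pyridylmethyl ketone, and this soft enolate is C-alkylated by the primary iodide formed in the flask (Finkelstein) at high dilution to close the 16-membered carbocycle; acid then eliminates methanol and closes ring B by aza-Michael addition as in step 2, the protonated amine of unit A being protected against retro-Mannich cleavage.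

**Step 8**
Reactants: 15 macrocyclic pyridinium chloride hydrochloride
Product: 17 target (unit A 1S,3S,9R,9aR; unit B 1R,3S,9S,9aR), via unequilibrated ketone mixture 16 (not isolated)
Conditions: H2 (50 bar), [Ir(cod)Cl]2 (2 mol %), SegPhos (4.4 mol %, the enantiomer that delivers 9S,9aR in unit B), CH2Cl2/MeOH, 40 °C; aq. NaHCO3; then Et3N, MeOH, 25 °C
Reagents that add atoms: none
Why: Proposed new method: the same pyridinium hydrogenation as in step 3 with the opposite ligand hand delivers hydrogen cis to C9 and C9a of unit B under catalyst control (9S,9aR; unit A is remote and already saturated), closest precedent again being Ir-catalysed asymmetric hydrogenation of 2,3-disubstituted N-alkylpyridinium salts; this cis relation is kept kinetic, and mild amine base only enolises C1 and C3 of unit B to the stable 1R (equatorial chain, trans to the axial C9 chain) and 3S (equatorial methyl) epimers.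

**Compound list**
1 | 3-bromo-2-methylpyridine | Cc1ncccc1Br | starting material
2 | 5-chloropent-1-ene | C=CCCCCl | starting material
3 | 9-(5-chloropentyl)-9-borabicyclo[3.3.1]nonane | ClCCCCCB1C2CCCC1CCC2 | intermediate (not isolated)
4 | 3-(5-chloropentyl)-2-methylpyridine | Cc1ncccc1CCCCCCl | intermediate
5 | methyl 3-methoxy-2-methylpropanoate (racemic) | COCC(C)C(=O)OC | starting material
6 | 1-[3-(5-chloropentyl)pyridin-2-yl]-4-methoxy-3-methylbutan-2-one (racemic) | COCC(C)C(=O)Cc1ncccc1CCCCCCl | intermediate (not isolated)
7 | 9-(5-chloropentyl)-3-methyl-2-oxo-1,2,3,4-tetrahydroquinolizin-5-ium chloride (C3 racemic) | CC1C[n+]2cccc(CCCCCCl)c2CC1=O.[Cl-] | intermediate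
8 | (9R,9aR)-9-(5-chloropentyl)-3-methyloctahydro-2H-quinolizin-2-one (H9/H9a cis; C3 epimers) | CC1CN2CCC[C@@H](CCCCCCl)[C@H]2CC1=O | intermediate (not isolated)
9 | (3S,9R,9aS)-9-(5-chloropentyl)-3-methyloctahydro-2H-quinolizin-2-one (H9/H9a trans) | C[C@H]1CN2CCC[C@@H](CCCCCCl)[C@@H]2CC1=O | intermediate
10 | 3-(5-iodopentyl)-2-methylpyridine | Cc1ncccc1CCCCCI | intermediate
11 | (1S,3S,9R,9aR)-9-(5-chloropentyl)-3-methyl-1-[5-(2-methylpyridin-3-yl)pentyl]octahydro-2H-quinolizin-2-one | C[C@H]1CN2CCC[C@@H](CCCCCCl)[C@@H]2[C@H](CCCCCc3cccnc3C)C1=O | intermediate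
12 | (1S,3S,9R,9aR)-9-(5-chloropentyl)-1-{5-[2-(4-methoxy-3-methyl-2-oxobutyl)pyridin-3-yl]pentyl}-3-methyloctahydro-2H-quinolizin-2-one | C[C@H]1CN2CCC[C@@H](CCCCCCl)[C@@H]2[C@H](CCCCCc3cccnc3CC(=O)C(C)COC)C1=O | intermediate
13 | iodide analogue of 12 (9-(5-iodopentyl)) | C[C@H]1CN2CCC[C@@H](CCCCCI)[C@@H]2[C@H](CCCCCc3cccnc3CC(=O)C(C)COC)C1=O | intermediate (not isolated)
14 | open-tail macrocycle: 16-membered carbocycle in which the pyridin-2-yl CH of unit B carries the chain from C9 of unit A and the 3-methoxy-2-methylpropanoyl group | C[C@H]1CN2CCC[C@H]3CCCCCC(C(=O)C(C)COC)c4ncccc4CCCCC[C@H](C1=O)[C@@H]32 | intermediate (not isolated)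
15 | macrocyclic pyridinium chloride hydrochloride (unit A 1S,3S,9R,9aR; unit B as 2-oxo-tetrahydroquinolizinium) | C[C@H]1C[NH+]2CCC[C@H]3CCCCCC4C(=O)C(C)C[n+]5cccc(CCCCC[C@H](C1=O)[C@@H]32)c45.[Cl-].[Cl-] | intermediate
16 | hydrogenation product before equilibration (unit B 9S,9aR; C1 and C3 of unit B epimeric) | C[C@H]1CN2CCC[C@H]3CCCCCC4C(=O)C(C)CN5CCC[C@H](CCCCC[C@H](C1=O)[C@@H]32)[C@H]45 | intermediate (not isolated)
17 | target: macrocyclic bis(3-methylquinolizidin-2-one), unit A 1S,3S,9R,9aR, unit B 1R,3S,9S,9aR | C[C@H]1CN2CCC[C@H]3CCCCC[C@H]4C(=O)[C@@H](C)CN5CCC[C@H](CCCCC[C@H](C1=O)[C@@H]32)[C@H]45 | target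

**Step count**
Total: 8 steps. Longest linear sequence: 7 steps (1, 2, 3, 5, 6, 7, 8).

**Three steps most likely to fail**

Step 8 (catalyst-controlled hydrogenation of the macrocyclic pyridinium; the same untested substrate class is first tried in step 3). The fallback sets out from 15 and comes back at 16. Compound 15 is reduced without facial control (H2, 4 bar, PtO2, AcOH), which adds hydrogen cis across ring A of unit B from both faces and also reduces both ketones, giving the diol mixture F6. Dess–Martin oxidation returns the diketones, namely 16 and, after the same amine equilibration, the unit B facial isomer F7. These are diastereomers because unit A is already a single enantiomer, so they are separated by chromatography (at most half the material is kept).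

Step 7 (16-membered ring closure by enolate C-alkylation). The fallback sets out from 11 and comes back at 14. The ring is closed before the acylation: 11 is treated with LiN(iPr)2 (2.2 equiv; ring ketone held as enolate) at 2 mM and warmed to 25 °C, so that the laterally lithiated 2-methyl group displaces the primary chloride and gives the macrocyclic 2-alkylpyridine F5. Lateral lithiation of F5 at the now secondary pyridylic carbon and acylation with 5 then give 14, which is cyclised with HCl/AcOH to 15 as in the route.

Step 6 (lateral lithiation and acylation beside an unprotected ketone). The fallback sets out from 7 and comes back at 16. Ring B of unit B is closed before the fragments are joined: 7 is neutralised (NaHCO3) to the 2-pyridone methide F1 and exchanged with NaI to the iodide F2, which has no acidic C–H. The lithium enolate of 9 is alkylated with F2 as in step 5 to give the coupled enaminone F3. Heating F3 with NaI in MeCN at 1 mM lets the nucleophilic methide carbon displace the iodide formed in the flask and closes the carbocycle as the pyridinium iodide F4 (competing quaternisation of the unit A amine is the weak point here). F4 is hydrogenated under the step 8 conditions to 16.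

**Further compounds**
F1 | step 6 | 9-(5-chloropentyl)-3-methyl-3,4-dihydro-2H-quinolizin-2-one (C3 racemic) | CC1CN2C=CC=C(CCCCCCl)C2=CC1=O
F2 | step 6 | 9-(5-iodopentyl)-3-methyl-3,4-dihydro-2H-quinolizin-2-one (C3 racemic) | CC1CN2C=CC=C(CCCCCI)C2=CC1=O
F3 | step 6 | (1S,3S,9R,9aR)-9-(5-chloropentyl)-3-methyl-1-[5-(3-methyl-2-oxo-3,4-dihydro-2H-quinolizin-9-yl)pentyl]octahydro-2H-quinolizin-2-one | C[C@H]1CN2CCC[C@@H](CCCCCCl)[C@@H]2[C@H](CCCCCC3=CC=CN4CC(C)C(=O)C=C34)C1=O
F4 | step 6 | macrocyclic pyridinium iodide (unit A complete, amine as free base) | C[C@H]1CN2CCC[C@H]3CCCCCC4C(=O)C(C)C[n+]5cccc(CCCCC[C@H](C1=O)[C@@H]32)c45.[I-]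
F5 | step 7 | macrocyclic 2-alkylpyridine (unit A complete; unit B as 2,3-dialkylpyridine) | C[C@H]1CN2CCC[C@H]3CCCCCCc4ncccc4CCCCC[C@H](C1=O)[C@@H]32
F6 | step 8 | diol mixture from uncontrolled hydrogenation (unit B centres and both carbinol centres undefined) | C[C@H]1CN2CCC[C@H]3CCCCCC4C(O)C(C)CN5CCCC(CCCCC[C@H](C1O)[C@@H]32)C45
F7 | step 8 | unit B facial isomer of the target (unit A 1S,3S,9R,9aR; unit B 1S,3R,9R,9aS) | C[C@H]1CN2CCC[C@H]3CCCCC[C@@H]4C(=O)[C@H](C)CN5CCC[C@@H](CCCCC[C@H](C1=O)[C@@H]32)[C@@H]45
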